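**Retrosynthetic overview**
1. The last C–C bond joins C4 of the upper (guibourtinidol) unit to C8 of the lower (epiafzelechin) unit: a Lewis acid generates the upper C4 cation, which is captured by the benzyl-protected lower flavan-3-ol; global hydrogenolysis ends the route.
2. Ring C of the lower unit is built on ring A in one [3+3] operation: the benzylic CH2 (C4) of a 2-bromobenzyl bromide is joined to the enolate carbon (C3) of 4-benzyloxyacetophenone, and the same enolate oxygen (O1) is then arylated under CuI catalysis at the bromine-bearing ring carbon (C8a), giving the flav-2-ene.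
3. The enabling feature: C4 and C8a are ortho neighbours on ring A (a 1,3-dielectrophile as the bromide pair), and O1–C2–C3 is the O–C=C unit of the enolate of the ring B aryl ketone (a 1,3-dinucleophile). The C5 and C7 oxygens sit meta to C8a and leave it reactive. The C2=C3 alkene is a temporary oxidation level.
4. Stereocentres follow the annulation: reagent-controlled hydroboration sets C2/C3 trans, and oxidation then hydride reduction inverts C3 to give the cis lower unit. The upper unit comes from the same annulation and hydroboration, then C4 oxidation; its C4 centre is set in the coupling, anti to the 3-hydroxy group.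
5. Ring order: lower ring C (steps 1–7), upper ring C (steps 8–13), interflavan bond (step 14), deprotection (step 15).

Key step: step 4

Remark: IpcBH2 made from (+)-α-pinene is assumed to add to the 2-aryl-4H-chromenes with the facial sense it shows with 1-arylcycloalkenes, giving the (2R,3S) alcohols; should the sense be the opposite, the reagent from (−)-α-pinene is used in steps 5 and 12.

**Route**

Step 1
Reactants: 1 1,3-bis(benzyloxy)-5-bromobenzene
Product: 3 2,4-bis(benzyloxy)-6-bromobenzaldehyde, via iminium salt 2 (not isolated)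
Conditions: POCl3, DMF, 0 to 70 °C; then H2O
Reagents that add atoms: N,N-dimethylformamide CN(C)C=O; water O
Why: Vilsmeier–Haack formylation, in which the chloroiminium ion attacks para to one benzyloxy group and ortho to the other, next to bromine and not at the carbon crowded between the two ether groups, as is the rule for 1-bromo-3,5-dialkoxybenzenes, and the iminium salt is hydrolysed on work-up.

Step 2
Reactants: 3 2,4-bis(benzyloxy)-6-bromobenzaldehyde
Product: 4 [2,4-bis(benzyloxy)-6-bromophenyl]methanol
Conditions: NaBH4, THF/MeOH, 0 °C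
Reagents that add atoms: none
Why: Borohydride reduction of an aryl aldehyde to the benzylic alcohol, which leaves the aryl bromide and the benzyl ethers untouched.

Step 3
Reactants: 4 [2,4-bis(benzyloxy)-6-bromophenyl]methanol
Product: 5 1,5-bis(benzyloxy)-3-bromo-2-(bromomethyl)benzene
Conditions: PBr3, Et2O, 0 °C; crude product used at once
Reagents that add atoms: phosphorus tribromide BrP(Br)Br
Why: Bromide-for-hydroxyl exchange with PBr3 (SN2 displacement on the phosphite ester) at a primary benzylic carbon, the electron-rich benzylic bromide being carried straight into step 4 instead of being stored.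

Step 4
Reactants: 5 1,5-bis(benzyloxy)-3-bromo-2-(bromomethyl)benzene; 6 1-[4-(benzyloxy)phenyl]ethanone
Product: 9 5,7-bis(benzyloxy)-2-[4-(benzyloxy)phenyl]-4H-chromene, via lithium enolate 7 (not isolated), via bromoketone 8 (not isolated)
Conditions: 6 (1.5 equiv), LiN(SiMe3)2, THF, −78 °C; 5, −78 to 0 °C; then DMF, Cs2CO3, CuI (10 mol %), 1,10-phenanthroline (20 mol %), 100 °C (THF distilled off), one pot
Reagents that add atoms: none
Why: The lithium enolate 7 attacks the benzylic CH2Br of 5 in an SN2 alkylation (C3–C4 bond), and after the change to Cs2CO3/DMF the enolate of bromoketone 8 is O-arylated at the bromine-bearing ring carbon under CuI/1,10-phenanthroline catalysis (oxidative addition of monovalent copper into C8a–Br, C–O reductive elimination from trivalent copper; O1–C8a bond), a [3+3] annulation that delivers ring C as the flav-2-ene. The closest known reaction type is the CuI-catalysed domino C-benzylation/enolate O-arylation of 1,3-dicarbonyl compounds with 2-bromobenzyl bromides to 4H-chromenes, together with the Ullmann-type ring closure of ketone enolates onto aryl bromides. Ring C is the only ring closed, in a 6-exo attack of the enolate oxygen on the aryl carbon; the competing C-arylation would need a four-membered ring and cannot interfere. No stereocentre is formed, since C2 and C3 end as the C2=C3 enol ether, and the E and Z enolates of 8 equilibrate through the ketone, so both drain through the Z enolate that can reach C8a. The step needs C- over O-alkylation (lithium enolate in THF with a soft benzylic bromide), mono- over dialkylation (excess enolate at low temperature) and reaction of the benzylic before the aryl C–Br bond (the aryl bromide is inert until CuI is added). The two benzyloxy groups stand meta to the bromine and therefore do not slow the CuI-catalysed closure.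

Step 5
Reactants: 9 5,7-bis(benzyloxy)-2-[4-(benzyloxy)phenyl]-4H-chromene
Product: 11 (2R,3S)-5,7-bis(benzyloxy)-2-[4-(benzyloxy)phenyl]chroman-3-ol, via alkylborane 10 (not isolated)
Conditions: IpcBH2 (from (+)-α-pinene), THF, −25 to 0 °C; then NaOH, H2O2, H2O, 0 °C to rt
Reagents that add atoms: hydrogen peroxide OO
Why: Asymmetric hydroboration–oxidation of a trisubstituted aryl enol ether, in which boron goes to C3 (distal to both O1 and the aryl group) and hydrogen to C2 on the same face, so that the 2-aryl and 3-hydroxy groups come out trans, the isopinocampheyl group selects the face that gives (2R,3S), and the C–B bond is oxidised with retention.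

Step 6
Reactants: 11 (2R,3S)-5,7-bis(benzyloxy)-2-[4-(benzyloxy)phenyl]chroman-3-ol
Product: 12 (2R)-5,7-bis(benzyloxy)-2-[4-(benzyloxy)phenyl]chroman-3-one
Conditions: Dess–Martin periodinane, pyridine, CH2Cl2, 0 °C
Reagents that add atoms: none
Why: Dess–Martin oxidation of the secondary alcohol under buffered, non-basic conditions, so that the C2 stereocentre next to the new ketone is not enolised.

Step 7
Reactants: 12 (2R)-5,7-bis(benzyloxy)-2-[4-(benzyloxy)phenyl]chroman-3-one
Product: 13 (2R,3R)-5,7-bis(benzyloxy)-2-[4-(benzyloxy)phenyl]chroman-3-ol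
Conditions: LiBH(sec-Bu)3, THF, −78 °C; then H2O
Reagents that add atoms: none
Why: Reduction of the cyclic ketone with a bulky trialkylborohydride, which attacks C3 from the face away from the neighbouring aryl group and so gives the 2,3-cis alcohol with (3R) configuration, the usual outcome for flavan-3-ones.

Step 8
Reactants: 14 2-bromo-4-hydroxybenzaldehyde
Product: 15 4-(benzyloxy)-2-bromobenzaldehyde
Conditions: BnBr, K2CO3, DMF, rt
Reagents that add atoms: benzyl bromide BrCc1ccccc1
Why: Williamson ether synthesis on the phenol (phenoxide SN2 on benzyl bromide).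

Step 9
Reactants: 15 4-(benzyloxy)-2-bromobenzaldehyde
Product: 16 [4-(benzyloxy)-2-bromophenyl]methanol
Conditions: NaBH4, THF/MeOH, 0 °C
Reagents that add atoms: none
Why: Borohydride reduction of the aryl aldehyde, with the aryl bromide and the benzyl ether inert.

Step 10
Reactants: 16 [4-(benzyloxy)-2-bromophenyl]methanol
Product: 17 4-(benzyloxy)-2-bromo-1-(bromomethyl)benzene
Conditions: PBr3, Et2O, 0 °C; crude product used at once
Reagents that add atoms: phosphorus tribromide BrP(Br)Br
Why: Bromide-for-hydroxyl exchange with PBr3 at a primary benzylic carbon, as in step 3.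

Step 11
Reactants: 17 4-(benzyloxy)-2-bromo-1-(bromomethyl)benzene; 6 1-[4-(benzyloxy)phenyl]ethanone
Product: 20 7-(benzyloxy)-2-[4-(benzyloxy)phenyl]-4H-chromene, via sodium enolate 18 (not isolated), via bromoketone 19 (not isolated)
Conditions: 6 (1.5 equiv), NaN(SiMe3)2, THF, −78 °C; 17, −78 to −20 °C; then DMF, Cs2CO3, CuI (10 mol %), 1,10-phenanthroline (20 mol %), 100 °C (THF distilled off), one pot
Reagents that add atoms: none
Why: One-pot enolate C-benzylation and CuI-catalysed enolate O-arylation of the kind used in step 4, run here through the more reactive sodium enolate 18 so that the SN2 benzylation of the less hindered bromide 17 is complete at low temperature before bromoketone 19 is closed to ring C of the upper unit, with no stereocentre formed.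

Step 12
Reactants: 20 7-(benzyloxy)-2-[4-(benzyloxy)phenyl]-4H-chromene
Product: 22 (2R,3S)-7-(benzyloxy)-2-[4-(benzyloxy)phenyl]chroman-3-ol, via alkylborane 21 (not isolated)
Conditions: IpcBH2 (from (+)-α-pinene), THF, −25 to 0 °C; then NaOH, H2O2, H2O, 0 °C to rt
Reagents that add atoms: hydrogen peroxide OO
Why: Asymmetric hydroboration–oxidation as in step 5, where syn addition of hydrogen (C2) and boron (C3) under control of the isopinocampheyl group gives the (2R,3S)-trans alcohol.

Step 13
Reactants: 22 (2R,3S)-7-(benzyloxy)-2-[4-(benzyloxy)phenyl]chroman-3-ol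
Product: 23 (2R,3S,4S)-7-(benzyloxy)-2-[4-(benzyloxy)phenyl]-4-(2-ethoxyethoxy)chroman-3-ol
Conditions: DDQ, 2-ethoxyethanol, CH2Cl2, rt
Reagents that add atoms: 2-ethoxyethanol CCOCCO
Why: Oxidative C4 etherification of a flavan-3-ol, in which DDQ abstracts hydride from C4 (benzylic, para to the C7 ether and ortho to O1 on the more electron-rich ring A) and 2-ethoxyethanol traps the cation, the (4S) epimer being expected by analogy with 5-oxygenated flavan-3-ols, although the configuration at C4 is without consequence because it is erased in step 14.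

Step 14
Reactants: 23 (2R,3S,4S)-7-(benzyloxy)-2-[4-(benzyloxy)phenyl]-4-(2-ethoxyethoxy)chroman-3-ol; 13 (2R,3R)-5,7-bis(benzyloxy)-2-[4-(benzyloxy)phenyl]chroman-3-ol
Product: 24 (2R,3R)-5,7-bis(benzyloxy)-2-[4-(benzyloxy)phenyl]-8-{(2R,3S,4S)-7-(benzyloxy)-2-[4-(benzyloxy)phenyl]-3-hydroxychroman-4-yl}chroman-3-ol
Conditions: 13 (3 equiv), Me3SiOTf (0.2 equiv), 4 Å molecular sieves, CH2Cl2, −78 to −40 °C; then aq. NaHCO3; excess 13 recovered
Reagents that add atoms: none
Why: Lewis-acid-promoted Friedel–Crafts (interflavan) coupling, in which Me3SiOTf ionises the C4 ether to the benzylic cation stabilised by O1 and the C7 ether, the phloroglucinol-type ring of 13 attacks through C8 (less hindered than C6) on the face anti to the adjacent 3-hydroxy group, which sets (4S) with all three ring C substituents equatorial, and the excess of 13 suppresses a second alkylation.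

Step 15
Reactants: 24 (2R,3R)-5,7-bis(benzyloxy)-2-[4-(benzyloxy)phenyl]-8-{(2R,3S,4S)-7-(benzyloxy)-2-[4-(benzyloxy)phenyl]-3-hydroxychroman-4-yl}chroman-3-ol
Product: 25 (2R,3R)-2-(4-hydroxyphenyl)-8-[(2R,3S,4S)-3,7-dihydroxy-2-(4-hydroxyphenyl)chroman-4-yl]chroman-3,5,7-triol
Conditions: H2 (1 atm), Pd(OH)2/C, THF/MeOH/H2O, rt
Reagents that add atoms: none
Why: Hydrogenolysis of the five benzyl ethers over Pd(OH)2/C under neutral conditions, which spare the acid-labile interflavan bond and the base-labile C2 centres.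

**Compound list**
1 | 1,3-bis(benzyloxy)-5-bromobenzene | Brc1cc(OCc2ccccc2)cc(OCc2ccccc2)c1 | starting material
2 | N-[2,4-bis(benzyloxy)-6-bromobenzylidene]-N-methylmethanaminium dichlorophosphate | C[N+](C)=Cc1c(Br)cc(OCc2ccccc2)cc1OCc1ccccc1.[O-]P(=O)(Cl)Cl | intermediate
3 | 2,4-bis(benzyloxy)-6-bromobenzaldehyde | O=Cc1c(Br)cc(OCc2ccccc2)cc1OCc1ccccc1 | intermediate
4 | [2,4-bis(benzyloxy)-6-bromophenyl]methanol | OCc1c(Br)cc(OCc2ccccc2)cc1OCc1ccccc1 | intermediate
5 | 1,5-bis(benzyloxy)-3-bromo-2-(bromomethyl)benzene | BrCc1c(Br)cc(OCc2ccccc2)cc1OCc1ccccc1 | intermediate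
6 | 1-[4-(benzyloxy)phenyl]ethanone | CC(=O)c1ccc(OCc2ccccc2)cc1 | starting material
7 | lithium 1-[4-(benzyloxy)phenyl]ethenolate | [Li+].[O-]C(=C)c1ccc(OCc2ccccc2)cc1 | intermediate
8 | 3-[2,4-bis(benzyloxy)-6-bromophenyl]-1-[4-(benzyloxy)phenyl]propan-1-one | O=C(CCc1c(Br)cc(OCc2ccccc2)cc1OCc1ccccc1)c1ccc(OCc2ccccc2)cc1 | intermediate
9 | 5,7-bis(benzyloxy)-2-[4-(benzyloxy)phenyl]-4H-chromene | C(c1ccccc1)Oc1ccc(cc1)C1=CCc2c(OCc3ccccc3)cc(OCc3ccccc3)cc2O1 | intermediate
10 | isopinocampheyl[2,3-trans-5,7-bis(benzyloxy)-2-(4-(benzyloxy)phenyl)chroman-3-yl]borane | C[C@H]1[C@H](B[C@H]3Cc4c(OCc5ccccc5)cc(OCc5ccccc5)cc4O[C@@H]3c3ccc(OCc4ccccc4)cc3)C[C@@H]2C[C@H]1C2(C)C | intermediate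
11 | (2R,3S)-5,7-bis(benzyloxy)-2-[4-(benzyloxy)phenyl]chroman-3-ol | O[C@H]1Cc2c(OCc3ccccc3)cc(OCc3ccccc3)cc2O[C@@H]1c1ccc(OCc2ccccc2)cc1 | intermediate
12 | (2R)-5,7-bis(benzyloxy)-2-[4-(benzyloxy)phenyl]chroman-3-one | O=C1Cc2c(OCc3ccccc3)cc(OCc3ccccc3)cc2O[C@@H]1c1ccc(OCc2ccccc2)cc1 | intermediate
13 | (2R,3R)-5,7-bis(benzyloxy)-2-[4-(benzyloxy)phenyl]chroman-3-ol | O[C@@H]1Cc2c(OCc3ccccc3)cc(OCc3ccccc3)cc2O[C@@H]1c1ccc(OCc2ccccc2)cc1 | intermediate
14 | 2-bromo-4-hydroxybenzaldehyde | O=Cc1ccc(O)cc1Br | starting material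
15 | 4-(benzyloxy)-2-bromobenzaldehyde | O=Cc1ccc(OCc2ccccc2)cc1Br | intermediate
16 | [4-(benzyloxy)-2-bromophenyl]methanol | OCc1ccc(OCc2ccccc2)cc1Br | intermediate
17 | 4-(benzyloxy)-2-bromo-1-(bromomethyl)benzene | BrCc1ccc(OCc2ccccc2)cc1Br | intermediate
18 | sodium 1-[4-(benzyloxy)phenyl]ethenolate | [Na+].[O-]C(=C)c1ccc(OCc2ccccc2)cc1 | intermediate
19 | 3-[4-(benzyloxy)-2-bromophenyl]-1-[4-(benzyloxy)phenyl]propan-1-one | O=C(CCc1ccc(OCc2ccccc2)cc1Br)c1ccc(OCc2ccccc2)cc1 | intermediate
20 | 7-(benzyloxy)-2-[4-(benzyloxy)phenyl]-4H-chromene | C(c1ccccc1)Oc1ccc(cc1)C1=CCc2ccc(OCc3ccccc3)cc2O1 | intermediate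
21 | isopinocampheyl[2,3-trans-7-(benzyloxy)-2-(4-(benzyloxy)phenyl)chroman-3-yl]borane | C[C@H]1[C@H](B[C@H]3Cc4ccc(OCc5ccccc5)cc4O[C@@H]3c3ccc(OCc4ccccc4)cc3)C[C@@H]2C[C@H]1C2(C)C | intermediate
22 | (2R,3S)-7-(benzyloxy)-2-[4-(benzyloxy)phenyl]chroman-3-ol | O[C@H]1Cc2ccc(OCc3ccccc3)cc2O[C@@H]1c1ccc(OCc2ccccc2)cc1 | intermediate
23 | (2R,3S,4S)-7-(benzyloxy)-2-[4-(benzyloxy)phenyl]-4-(2-ethoxyethoxy)chroman-3-ol | O[C@H]1[C@@H](OCCOCC)c2ccc(OCc3ccccc3)cc2O[C@@H]1c1ccc(OCc2ccccc2)cc1 | intermediate
24 | (2R,3R)-5,7-bis(benzyloxy)-2-[4-(benzyloxy)phenyl]-8-{(2R,3S,4S)-7-(benzyloxy)-2-[4-(benzyloxy)phenyl]-3-hydroxychroman-4-yl}chroman-3-ol | c5ccccc5COc1ccc([C@H]2Oc3cc(OCc5ccccc5)ccc3[C@@H](c3c(OCc5ccccc5)cc(OCc5ccccc5)c4c3O[C@H](c3ccc(OCc5ccccc5)cc3)[C@H](O)C4)[C@@H]2O)cc1 | intermediate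
25 | (2R,3R)-2-(4-hydroxyphenyl)-8-[(2R,3S,4S)-3,7-dihydroxy-2-(4-hydroxyphenyl)chroman-4-yl]chroman-3,5,7-triol | Oc1ccc([C@H]2Oc3cc(O)ccc3[C@@H](c3c(O)cc(O)c4c3O[C@H](c3ccc(O)cc3)[C@H](O)C4)[C@@H]2O)cc1 | target

**Totals and risks**

Total step count: 15. Longest linear sequence: 9 steps (1, 2, 3, 4, 5, 6, 7, 14, 15).

The three steps most likely to fail:

Step 13. Hydride loss may occur from C2 (benzylic to ring B and next to O1) instead of C4, which would open ring C, or the C4 ether may be oxidised further. Ring A of this 5-deoxy flavan is a weaker donor than the rings for which the reaction is established. The fallback sets out from 22 and comes back at 24. Benzylic acetoxylation of 22 with Pb(OAc)4 in benzene, an inner-sphere ligand transfer from tetravalent lead that needs no charge-transfer complex with the arene, should give (2R,3R,4S)-7-(benzyloxy)-2-[4-(benzyloxy)phenyl]-3-hydroxychroman-4-yl acetate F1. F1 then takes the place of 23 in the coupling with 13, where Me3SiOTf ionises the benzylic acetate to the same C4 cation and 24 results.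

Step 14. Capture of the planar C4 cation may lack facial selectivity, so that the 3,4-cis (4R) dimer forms beside 24, or the dimer may be alkylated a second time at C6 of its lower unit. The fallback sets out from 23 and comes back at 24, and relies on neighbouring-group participation. Acetylation of the 3-hydroxy group of 23 (Ac2O, pyridine) gives (2R,3S,4S)-7-(benzyloxy)-2-[4-(benzyloxy)phenyl]-4-(2-ethoxyethoxy)chroman-3-yl acetate F2. On ionisation the acetate bridges C3 and C4 on its own face as a dioxolanylium ion, so 13 can only enter anti. This gives (2R,3S,4S)-7-(benzyloxy)-2-[4-(benzyloxy)phenyl]-4-{(2R,3R)-5,7-bis(benzyloxy)-2-[4-(benzyloxy)phenyl]-3-hydroxychroman-8-yl}chroman-3-yl acetate F3. Methanolysis (K2CO3, MeOH/THF) then removes the acetate to give 24.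

Step 4. The electron-rich benzylic bromide 5 may ionise and alkylate itself before it meets the enolate, or the methyl ketone enolate may be benzylated twice. The fallback sets out from 3 (with 6) and comes back at 9, forming the two bonds in separate steps. Claisen–Schmidt condensation of aldehyde 3 with ketone 6 (KOH, EtOH) gives (E)-3-[2,4-bis(benzyloxy)-6-bromophenyl]-1-[4-(benzyloxy)phenyl]prop-2-en-1-one F4. Conjugate reduction of the enone with [(Ph3P)CuH]6 in THF gives bromoketone 8, now isolated. The ring closure with CuI, 1,10-phenanthroline and Cs2CO3 in DMF at 100 °C then gives 9. This avoids bromide 5 and the alkylation altogether.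

Further compounds
F1 | step 13 | (2R,3R,4S)-7-(benzyloxy)-2-[4-(benzyloxy)phenyl]-3-hydroxychroman-4-yl acetate | O[C@H]1[C@@H](OC(C)=O)c2ccc(OCc3ccccc3)cc2O[C@@H]1c1ccc(OCc2ccccc2)cc1
F2 | step 14 | (2R,3S,4S)-7-(benzyloxy)-2-[4-(benzyloxy)phenyl]-4-(2-ethoxyethoxy)chroman-3-yl acetate | CC(=O)O[C@H]1[C@@H](OCCOCC)c2ccc(OCc3ccccc3)cc2O[C@@H]1c1ccc(OCc2ccccc2)cc1
F3 | step 14 | (2R,3S,4S)-7-(benzyloxy)-2-[4-(benzyloxy)phenyl]-4-{(2R,3R)-5,7-bis(benzyloxy)-2-[4-(benzyloxy)phenyl]-3-hydroxychroman-8-yl}chroman-3-yl acetate | c5ccccc5COc1ccc([C@H]2Oc3cc(OCc5ccccc5)ccc3[C@@H](c3c(OCc5ccccc5)cc(OCc5ccccc5)c4c3O[C@H](c3ccc(OCc5ccccc5)cc3)[C@H](O)C4)[C@@H]2OC(C)=O)cc1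
F4 | step 4 | (E)-3-[2,4-bis(benzyloxy)-6-bromophenyl]-1-[4-(benzyloxy)phenyl]prop-2-en-1-one | O=C(/C=C/c1c(Br)cc(OCc2ccccc2)cc1OCc1ccccc1)c1ccc(OCc2ccccc2)cc1
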